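**Plan** (zeylenone numbering: C1 = C(OH)CH2OBz, C2 = CHOAc, C3 = CHOBz, C4=C5 alkene, C6 = C=O, C7 = CH2OBz)
Retrosynthesis: C6=O goes back to a C6 carbinol and the cis O1/O2 pair to a C1=C2 alkene. Then C1=C2 and C4=C5 of the resulting cyclohexa-1,4-diene are cut together.
Enabling feature: in the six-membered ring the oxygen-bearing carbons C3 and C6 lie 1,4 to each other. Each is flanked by one end of both bonds (C2/C4 and C1/C5), so the ring is two penta-1,4-dien-3-ol units joined head to head, and an O3–Si–O6 bridge can hold them.
Forward: the dienol C5–C6–C1–C7 and divinylcarbinol (C2–C3–C4) are tied as a mixed silaketal. One double ring-closing metathesis closes the seven-membered silaketal ring (C4=C5) and then the carbocycle (C1=C2).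
Stereochemistry: C6 comes from a kinetic resolution. C6 sets C3 through the tether by selecting between two vinyl groups. The bridge then directs OsO4 to set C1 and C2, and C6 is finally erased by oxidation.
Endgame: acetate on O2, tether off, benzoate on O3, C6–OH to the ketone.

Key step: step 6

Step 1
Reactants: 1 acrolein; 2 methyl acrylate
Product: 3 methyl 3-hydroxy-2-methylidenepent-4-enoate (racemic)
Conditions: DABCO (0.3 equiv), excess 2, neat, rt
Reagents that add atoms: none
Why: Morita–Baylis–Hillman reaction: DABCO adds to the acrylate, the ammonium enolate attacks the aldehyde carbon of acrolein, and loss of DABCO restores the 2-methylidene unit, so C5–C6–C1–C7 arrives in one step.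

Step 2
Reactants: 3 methyl 3-hydroxy-2-methylidenepent-4-enoate (racemic)
Product: 4 methyl (3S)-3-hydroxy-2-methylidenepent-4-enoate
Conditions: Ti(OiPr)4 (15 mol %), L-(+)-diisopropyl tartrate (18 mol %), t-BuOOH (0.6 equiv), 4 Å MS, CH2Cl2, −20 °C, stopped a little past half conversion
Reagents that add atoms: none
Why: Sharpless kinetic resolution of a secondary allylic alcohol: only the vinyl group can be epoxidised because the acrylate alkene is too electron-poor, L-(+)-DIPT should consume the R enantiomer (R here only because C1 outranks the vinyl carbon), and the S alcohol carrying the C6 stereocentre should remain.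

Step 3
Reactants: 4 methyl (3S)-3-hydroxy-2-methylidenepent-4-enoate
Product: 5 (3S)-2-methylidenepent-4-ene-1,3-diol
Conditions: iBu2AlH (3.3 equiv), CH2Cl2, −78 to 0 °C; aq. Rochelle salt
Reagents that add atoms: none
Why: 1,2-Reduction of the ester with iBu2AlH is standard for Baylis–Hillman esters, and the carbinol centre is not touched.

Step 4
Reactants: 5 (3S)-2-methylidenepent-4-ene-1,3-diol
Product: 6 (3S)-3-hydroxy-2-methylidenepent-4-en-1-yl benzoate
Conditions: BzCl (1.05 equiv), Et3N, CH2Cl2, −78 to −40 °C
Reagents that add atoms: benzoyl chloride O=C(Cl)c1ccccc1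
Why: Selective acylation: the primary allylic hydroxyl should react much faster than the flanked secondary bis-allylic one at low temperature, which installs the C7 benzoate of the target.

Step 5
Reactants: 6 (3S)-3-hydroxy-2-methylidenepent-4-en-1-yl benzoate; 7 penta-1,4-dien-3-ol (divinylcarbinol)
Product: 9 (3S)-3-{[di(propan-2-yl)(penta-1,4-dien-3-yloxy)silyl]oxy}-2-methylidenepent-4-en-1-yl benzoate (mixed silaketal tetraene), via chlorosilane 8 (not isolated)
Conditions: iPr2SiCl2 (1.1 equiv), imidazole, CH2Cl2, 0 °C; then 7 (1.5 equiv), imidazole, 0 °C to rt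
Reagents that add atoms: dichlorodi(propan-2-yl)silane CC(C)[Si](Cl)(Cl)C(C)C
Why: Stepwise silaketal formation (temporary silicon tether): the hindered dichlorosilane should stop at the monoalkoxy chlorosilane 8 with one secondary alcohol, and the second alcohol then displaces the remaining chloride.

Step 6
Reactants: 9 mixed silaketal tetraene
Product: 11 [(1R,5S)-3,3-di(propan-2-yl)-2,4-dioxa-3-silabicyclo[3.2.2]nona-6,8-dien-6-yl]methyl benzoate (ring carbons C3 R and C6 S; O3 and O6 on the same face), via monocyclic triene 10 (not isolated)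
Conditions: second-generation Grubbs catalyst (H2IMes)(PCy3)Cl2Ru=CHPh (10 mol %), 1,4-benzoquinone (20 mol %), toluene (2 mM), 80 °C, argon sparge
Reagents that add atoms: none
Why: Double ring-closing metathesis: the ruthenium alkylidene loads on a monosubstituted vinyl group, [2+2] cycloaddition/cycloreversion joins C4 to C5 with loss of ethene to give the seven-membered silaketal 10 (Z alkene enforced by the ring), and the alkylidene then formed at the remaining vinyl carbon C2 takes the 1,1-disubstituted C1 alkene across that ring with loss of a second ethene. The closest known reaction types are temporary-silicon-tethered ring-closing metathesis of mixed silaketals made from penta-1,4-dien-3-ol and a chiral allylic alcohol, and ring-closing metathesis of 1,4,7-trienes to cyclohexa-1,4-dienes. Ring one is the 1,3-dioxa-2-silacyclohept-5-ene (closure of two terminal vinyl groups); ring two is the carbocycle C1–C6, closed transannularly so that O3–Si–O6 becomes the three-atom bridge of a bicyclo[3.2.2]nonadiene whose O···O span fits the C3···C6 distance of a boat cyclohexa-1,4-diene. C3 is the only new stereocentre: its two vinyl groups are diastereotopic, C6 selects between them through the tether (cis-4,7-disubstituted ring with both side chains pseudo-equatorial in the first closure), and only the cis isomer can close the second ring, while the trans isomer can re-open with ethene and be recycled. The step needs group selectivity and intra- over intermolecular metathesis: the geminal alkene pairs on C3 and on C6 cannot close on each other, so every productive pairing joins the two halves, high dilution disfavours oligomers, and 1,4-benzoquinone suppresses ruthenium hydride isomerisation of the skipped diene.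

Step 7
Reactants: 11 bicyclic silaketal diene
Product: 12 silaketal-bridged cis-1,2-diol (C1 S, C2 S, C3 R, C6 S; O1 and O2 on the face opposite to O3 and O6)
Conditions: OsO4 (2 mol %), NMO (1.05 equiv), acetone/H2O, 0 °C
Reagents that add atoms: N-methylmorpholine N-oxide C[N+]1([O-])CCOCC1; water O; OsO4 O=[Os](=O)(=O)=O (catalytic oxygen carrier)
Why: Upjohn dihydroxylation: the suprafacial [3+2] addition gives the cis-diol, the trisubstituted C1=C2 alkene is the more electron-rich of the two, and the face under the O–Si(iPr)2–O bridge is blocked, so O1 and O2 should enter anti to O3.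

Step 8
Reactants: 12 silaketal-bridged cis-1,2-diol
Product: 13 silaketal-bridged 2-O-acetate (C1 S, C2 S, C3 R, C6 S)
Conditions: Ac2O (1.5 equiv), pyridine, CH2Cl2, 0 °C to rt
Reagents that add atoms: acetic anhydride CC(=O)OC(C)=O
Why: Selective esterification: the secondary C2 hydroxyl is acetylated, while the tertiary C1 hydroxyl should stay free without a nucleophilic catalyst.

Step 9
Reactants: 13 silaketal-bridged 2-O-acetate
Product: 14 [(1R,2S,3R,6S)-2-acetoxy-1,3,6-trihydroxycyclohex-4-en-1-yl]methyl benzoate
Conditions: HF·pyridine, pyridine, THF, 0 °C to rt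
Reagents that add atoms: none
Why: Fluoride cleavage of both Si–O bonds is driven by Si–F bond formation, and the weakly acidic buffered medium should leave the esters in place and slow acyl migration.

Step 10
Reactants: 14 2-O-acetyl triol
Product: 15 (1R,2S,3R,6S)-2-acetoxy-3-benzoyloxy-1-(benzoyloxymethyl)cyclohex-4-ene-1,6-diol
Conditions: BzCl (1.1 equiv), pyridine, CH2Cl2, −20 °C
Reagents that add atoms: benzoyl chloride O=C(Cl)c1ccccc1
Why: Sterically controlled acylation: C6–OH is neopentyl-like next to the fully substituted C1 and C1–OH is tertiary, so the C3 allylic hydroxyl should be benzoylated first, with retention.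

Step 11
Reactants: 15 2-acetoxy-3-benzoyloxy-1,6-diol
Product: 16 2-O-acetylzeylenone, (1S,2S,3R)
Conditions: IBX (1.5 equiv), DMSO, rt
Reagents that add atoms: none
Why: IBX oxidation of the secondary allylic alcohol gives the enone without cleaving the 1,2-diol or touching the tertiary hydroxyl, and it removes the relay stereocentre C6.

**Compound list**
1 | acrolein | C=CC=O | starting material
2 | methyl acrylate | C=CC(=O)OC | starting material
3 | methyl 3-hydroxy-2-methylidenepent-4-enoate (racemic) | C=CC(O)C(=C)C(=O)OC | intermediate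
4 | methyl (3S)-3-hydroxy-2-methylidenepent-4-enoate | C=C[C@H](O)C(=C)C(=O)OC | intermediate
5 | (3S)-2-methylidenepent-4-ene-1,3-diol | C=C[C@H](O)C(=C)CO | intermediate
6 | (3S)-3-hydroxy-2-methylidenepent-4-en-1-yl benzoate | C=C[C@H](O)C(=C)COC(=O)c1ccccc1 | intermediate
7 | penta-1,4-dien-3-ol | C=CC(O)C=C | starting material
8 | (3S)-3-{[chlorodi(propan-2-yl)silyl]oxy}-2-methylidenepent-4-en-1-yl benzoate | C=C[C@H](O[Si](Cl)(C(C)C)C(C)C)C(=C)COC(=O)c1ccccc1 | intermediate
9 | mixed silaketal tetraene | C=C[C@H](O[Si](OC(C=C)C=C)(C(C)C)C(C)C)C(=C)COC(=O)c1ccccc1 | intermediate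
10 | 2-[(4S,7S)-7-ethenyl-2,2-di(propan-2-yl)-4,7-dihydro-1,3,2-dioxasilepin-4-yl]prop-2-en-1-yl benzoate (cis) | CC(C)[Si]1(C(C)C)O[C@@H](C=C)C=C[C@@H](C(=C)COC(=O)c2ccccc2)O1 | intermediate
11 | [(1R,5S)-3,3-di(propan-2-yl)-2,4-dioxa-3-silabicyclo[3.2.2]nona-6,8-dien-6-yl]methyl benzoate | CC(C)[Si]1(C(C)C)O[C@@H]2C=C[C@H](O1)C(COC(=O)c3ccccc3)=C2 | intermediate
12 | silaketal-bridged cis-1,2-diol | CC(C)[Si]1(C(C)C)O[C@@H]2C=C[C@H](O1)[C@](O)(COC(=O)c3ccccc3)[C@H]2O | intermediate
13 | silaketal-bridged 2-O-acetate | CC(C)[Si]1(C(C)C)O[C@@H]2C=C[C@H](O1)[C@](O)(COC(=O)c3ccccc3)[C@H]2OC(C)=O | intermediate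
14 | [(1R,2S,3R,6S)-2-acetoxy-1,3,6-trihydroxycyclohex-4-en-1-yl]methyl benzoate | O[C@@H]1C=C[C@H](O)[C@](O)(COC(=O)c2ccccc2)[C@H]1OC(C)=O | intermediate
15 | (1R,2S,3R,6S)-2-acetoxy-3-benzoyloxy-1-(benzoyloxymethyl)cyclohex-4-ene-1,6-diol | O=C(O[C@@H]1C=C[C@H](O)[C@](O)(COC(=O)c2ccccc2)[C@H]1OC(C)=O)c1ccccc1 | intermediate
16 | 2-O-acetylzeylenone | CC(=O)O[C@H]1[C@H](OC(=O)c2ccccc2)C=CC(=O)[C@]1(O)COC(=O)c1ccccc1 | target

Total step count: 11. Longest linear sequence: 11 steps (from 1 and 2; compound 7 enters as purchased at step 5).

**Steps most likely to fail**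

Step 6. The second, transannular closure may lag behind intermolecular metathesis. The skipped diene may also suffer double-bond migration followed by aromatisation.
Fallback, from 9 back to 11: the two closures are separated and the second one is run without the bridge.
- The first-generation Grubbs catalyst (PCy3)2Cl2Ru=CHPh does not engage 1,1-disubstituted alkenes, so it should stop at the monocyclic triene 10, which is now isolated.
- HF·pyridine takes the tether off to give the open (Z)-triene diol F1.
- The second-generation catalyst closes this 1,4,7-triene to the cis-cyclohexa-2,5-diene-1,4-diol F2.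
- iPr2Si(OTf)2 with 2,6-lutidine re-bridges the cis-1,4-diol, and the route is rejoined at 11.

Step 7. OsO4 may attack the less hindered C4=C5 alkene, or both alkenes may be oxidised.
Fallback, from 11 back to 12: the choice of alkene is handed to a directing group.
- K2CO3 in MeOH removes the benzoate to give the primary allylic alcohol F3.
- Stoichiometric OsO4·TMEDA in CH2Cl2 at −78 °C is steered by hydrogen bonding to this hydroxyl on to C1=C2 only. The bridge still fixes the face, and reductive work-up gives the triol F4.
- BzCl with collidine at low temperature re-benzoylates the primary hydroxyl, and the route is rejoined at 12.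

Step 10. Discrimination between the two allylic hydroxyls may be insufficient, and the acetyl group may migrate from O2 to O3 under base.
Fallback, from 14 to 16: the benzoate is put on last, when only one acylable hydroxyl is left.
- The bulkier TBSCl with imidazole should select the open C3 hydroxyl to give the 3-O-TBS ether F5.
- IBX oxidises C6–OH to give the silylated enone F6.
- HF·pyridine frees the hydroxy enone F7.
- BzCl with pyridine gives 16 directly.

**Further compounds**
F1 | step 6 | (3S,4Z,6S)-3,6-dihydroxy-2-methylideneocta-4,7-dien-1-yl benzoate | O[C@@H](C=C)/C=C\[C@@H](C(=C)COC(=O)c1ccccc1)O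
F2 | step 6 | [(3R,6S)-3,6-dihydroxycyclohexa-1,4-dien-1-yl]methyl benzoate (cis-diol) | O[C@@H]1C=C[C@H](O)C(COC(=O)c2ccccc2)=C1
F3 | step 7 | [(1R,5S)-3,3-di(propan-2-yl)-2,4-dioxa-3-silabicyclo[3.2.2]nona-6,8-dien-6-yl]methanol | CC(C)[Si]1(C(C)C)O[C@@H]2C=C[C@H](O1)C(CO)=C2
F4 | step 7 | silaketal-bridged 1,2,7-triol (O1 and O2 anti to the bridge) | CC(C)[Si]1(C(C)C)O[C@@H]2C=C[C@H](O1)[C@](O)(CO)[C@H]2O
F5 | step 10 | 3-O-TBS ether of 14 | CC(C)(C)[Si](C)(C)O[C@@H]1C=C[C@H](O)[C@](O)(COC(=O)c2ccccc2)[C@H]1OC(C)=O
F6 | step 10 | 3-O-TBS-3-debenzoyl-2-O-acetylzeylenone | CC(C)(C)[Si](C)(C)O[C@@H]1C=CC(=O)[C@](O)(COC(=O)c2ccccc2)[C@H]1OC(C)=O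
F7 | step 10 | 3-debenzoyl-2-O-acetylzeylenone | O[C@@H]1C=CC(=O)[C@](O)(COC(=O)c2ccccc2)[C@H]1OC(C)=O
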